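If one partner of a bimolecular step stands in excess, the other decays like a first-order lag whose time constant τ is the inverse of k[excess partner]. This is the pseudo-first-order picture, and I apply it to Qa + Qb → Qe + Qf.

all flasks: Qa 20 mM; Qd 12 mM (held)

|  | Qb | remark | time |
|---|---|---|---|
| Thursday's | 37 mM | run made earlier |  |
| Tuesday's | 61 mM | run made earlier |  |
| Monday's | 78 mM | run made earlier |  |
| theta | 80.0 mM |  | 8.0 h |
| epsilon | 40.0 mM |  | 8.0 h |

| run | time / h | Qa / % | Qf / % |
|---|---|---|---|
| Thursday's | 0.333 | 103 | 5 |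
| Thursday's | 0.667 | 97 | 3 |
| Thursday's | 1.00 | 95 | 9 |
| Thursday's | 2.00 | 87 | 12 |
| Thursday's | 4.00 | 81 | 23 |
| Tuesday's | 0.833 | 89 | 8 |
| Tuesday's | 1.50 | 83 | 17 |
| Tuesday's | 2.50 | 72 | 23 |
| Tuesday's | 3.00 | 74 | 25 |
| Tuesday's | 4.00 | 69 | 33 |
| Monday's | 0.333 | 94 | 6 |
| Monday's | 0.667 | 90 | 11 |
| Monday's | 1.00 | 84 | 14 |
| Monday's | 2.00 | 76 | 25 |
| Monday's | 4.00 | 57 | 41 |

(readings scatter by 2 percentage points)

- at the start none of Qc is dissolved
- candidate steps: Qa + Qb -> Qe + Qf; Qb + Qe <-> Qg; Qe + Qc <-> Qh; Qe -> Qj; Qd <-> Qc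

* part of the Qa that has reacted at the end, theta
* part of the Qa that has reacted at the end, epsilon
* what raising the concentration of Qb from its lowest to its highest value here does to the part of the Qa that has reacted (changes below 5 percentage points count as none) (it falls / it rises / no change)

Thursday's 37 mM of Qb stands above the 20 mM of Qa, so I follow Qa and take [Qb] as the concentration to watch. In Monday's run Qa and Qf sum to 98.0 % at 4.00 h, so little Qa hides elsewhere. The other candidate steps start from Qe or Qd and reach Qa, if at all, through [Qb]. The logarithm of Qa's fall by 4.00 h climbs from 0.211 on Thursday to 0.562 on Monday as the charge of Qb climbs. Dividing the summed logarithms of the three runs by that time and the summed charges gives the pooled rate constant k = 0.0271 M⁻¹ min⁻¹, which turns a charge of Qb into a time constant. Whatever [Qb] lost in those hours is folded into it.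

Two times remain: τ and the reading time 8.0 h. τ is 7.69 h in theta and 15.4 h in epsilon. The reacted part is one minus exp(−t/τ), so I reckon 64.7 % for theta and 40.5 % for epsilon. The forecast gives 63 % and 36 %, both below mine, and of the trend it says it rises: “Extra Qb clearly raises conversion.”

The flask gives 63.9 % in theta and 38.8 % in epsilon, and the trend is it rises, by 25 percentage points.

    Qa + Qb → Qe + Qf (k = 0.0330 M⁻¹ min⁻¹)
    Qb + Qe ⇌ Qg, settled at all times (K = 41200 M⁻¹)
    Qe + Qc ⇌ Qh, settled at all times (K = 200 M⁻¹)
    Qe → Qj (k = 6.44 × 10⁻⁴ min⁻¹)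
    Qd ⇌ Qc, rate k5*(csat - [Qc]) (kL = 0.00403 min⁻¹)

The gap between the two flasks comes from the difference in [Qb]: charged like epsilon, theta drops from 63.9 % to 38.8 %. The same k serves a neighbour of epsilon charged with 68 mM of Qb and read at 8.0 h, where it reckons 58.7 %. That neighbour gives 57.6 %.

(Readings and results come from a simulation for substances that don't exist; scatter was added.)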